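**Retrosynthetic overview**
1. The two flavonoid halves are joined only by the enol aryl ether between flavonol O3 and the flavanone B-ring carbon C4'. This C–O bond is made last and nothing is protected.
2. Acetophenone 1 is annulated through enaminone 2 to chromone 3, so the pyranone ring of the flavanone half is closed first.
3. Chromone 3 takes one aryl end of diboronic acid 4 in an asymmetric conjugate addition. This sets the only stereocentre (2S) and leaves a boronic acid handle in flavanone 5.
4. Flavanone 5 and kaempferol 6 (all of its rings bought preformed) are united through copper chelate 7 by a site-selective Chan–Lam etherification to give target 8.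

Assumption: the target is read as the (2S)-flavanone, and kaempferol and 2',6'-dihydroxy-4'-methoxyacetophenone are taken as purchasable bulk chemicals.

**Step 1**
Reactants: 1 1-(2,6-dihydroxy-4-methoxyphenyl)ethan-1-one (2',6'-dihydroxy-4'-methoxyacetophenone)
Product: 3 5-hydroxy-7-methoxy-4H-chromen-4-one, via enaminone 2 (not isolated)
Conditions: DMF-DMA (1.5 equiv), toluene, 90 °C, 2 h; then conc. HCl, CH2Cl2, 40 °C
Reagents that add atoms: N,N-dimethylformamide dimethyl acetal (DMF-DMA), COC(OC)N(C)C
Why: Enaminone chromone synthesis: the methyl ketone condenses with the amide acetal to the (E)-enaminone, and acid then drives intramolecular O-addition of an ortho phenol with loss of dimethylamine; the two ortho hydroxyls are equivalent, so only one chromone can form.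

**Step 2**
Reactants: 3 5-hydroxy-7-methoxy-4H-chromen-4-one, 4 benzene-1,4-diyldiboronic acid (3 equiv)
Product: 5 {4-[(2S)-5-hydroxy-7-methoxy-4-oxo-3,4-dihydro-2H-chromen-2-yl]phenyl}boronic acid
Conditions: [RhCl(C2H4)2]2 (1.5 mol %), (S)-MeO-F12-BIPHEP [(S)-6,6'-dimethoxy-2,2'-bis[bis(3,4,5-trifluorophenyl)phosphino]biphenyl] (3.3 mol %), KOH (10 mol %), 1,4-dioxane/H2O 10:1, 20 °C
Reagents that add atoms: none
Why: Hayashi–Miyaura asymmetric 1,4-addition of an arylboronic acid to a chromone: the aryl–rhodium species (monovalent rhodium) bearing the (S)-configured electron-poor diphosphine adds to one face of C2, in the same sense as (S)-BINAP giving (S)-3-arylcyclohexanones, which sets (2S); the ligand sense is assigned by that analogy and must be confirmed on the first run (chiral HPLC, CD), and the antipodal ligand is used if it proves opposite; the threefold excess of 4 limits transfer to one boron end, water protonates the rhodium enolate, and room temperature suppresses ring opening and 1,2-addition.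

**Step 3**
Reactants: 5 {4-[(2S)-5-hydroxy-7-methoxy-4-oxo-3,4-dihydro-2H-chromen-2-yl]phenyl}boronic acid, 6 kaempferol
Product: 8 5,7-dihydroxy-3-{4-[(2S)-5-hydroxy-7-methoxy-4-oxo-3,4-dihydro-2H-chromen-2-yl]phenoxy}-2-(4-hydroxyphenyl)-4H-chromen-4-one, via Cu(OAc)(phen)(kaempferol-3-olate) chelate 7 (not isolated)
Conditions: 6, Cu(OAc)2 (1.0 equiv), 1,10-phenanthroline (1.0 equiv), MeCN/DMF 4:1, rt, 30 min; then 5 (1.3 equiv), 4 Å MS, dry air, rt, 24–36 h; aq. Na2EDTA work-up
Reagents that add atoms: none
Why: Proposed new method: a chelation-directed, amine-free Chan–Lam etherification of an unprotected polyhydroxyflavonol. Of the free hydroxyls present, only the 3-hydroxy-4-keto site binds divalent copper as a five-membered O,O-chelate and is deprotonated by acetate alone, while the more acidic but monodentate 7- and 4'-phenols stay neutral and the hydrogen-bonded 5-hydroxyls of both partners are poor nucleophiles. The phenanthroline blocks the inert bis-flavonolate and leaves a site for boron-to-copper aryl transfer; aerobic oxidation to trivalent copper and C–O reductive elimination then deliver the aryl group to the copper-bound O3. The product ether no longer chelates, so copper is released and arylation stops at one aryl group. Without amine base and at room temperature, C2 of the flavanone should not racemise by retro-oxa-Michael opening, and the copper flavonolate should not enter its known high-temperature oxygenolysis. The closest known reaction type is the Chan–Lam–Evans O-arylation of phenols with arylboronic acids mediated by Cu(OAc)2, combined with the known ternary copper flavonolate complexes.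

**Compound list**
1 | 1-(2,6-dihydroxy-4-methoxyphenyl)ethan-1-one | CC(=O)c1c(O)cc(OC)cc1O | starting material
2 | (E)-3-(dimethylamino)-1-(2,6-dihydroxy-4-methoxyphenyl)prop-2-en-1-one | CN(C)/C=C/C(=O)c1c(O)cc(OC)cc1O | intermediate (not isolated)
3 | 5-hydroxy-7-methoxy-4H-chromen-4-one | COc1cc(O)c2c(c1)occc2=O | intermediate
4 | benzene-1,4-diyldiboronic acid | OB(O)c1ccc(cc1)B(O)O | starting material
5 | {4-[(2S)-5-hydroxy-7-methoxy-4-oxo-3,4-dihydro-2H-chromen-2-yl]phenyl}boronic acid | COc1cc(O)c2c(c1)O[C@H](c1ccc(cc1)B(O)O)CC2=O | intermediate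
6 | kaempferol (3,5,7-trihydroxy-2-(4-hydroxyphenyl)-4H-chromen-4-one) | O=c1c(O)c(-c2ccc(O)cc2)oc2cc(O)cc(O)c12 | starting material
7 | acetato(1,10-phenanthroline)copper kaempferol-3-olate, divalent copper chelated by O3 and the C4 carbonyl oxygen, formed from 6, Cu(OAc)2 and 1,10-phenanthroline | [O-]c1c(-c2ccc(O)cc2)oc2cc(O)cc(O)c2c1=O.CC(=O)[O-].[Cu+2].c1cnc2c(c1)ccc1cccnc12 | intermediate (not isolated)
8 | 5,7-dihydroxy-3-{4-[(2S)-5-hydroxy-7-methoxy-4-oxo-3,4-dihydro-2H-chromen-2-yl]phenoxy}-2-(4-hydroxyphenyl)-4H-chromen-4-one | COc1cc(O)c2c(c1)O[C@H](c1ccc(Oc3c(-c4ccc(O)cc4)oc4cc(O)cc(O)c4c3=O)cc1)CC2=O | target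

**Step count and risks**
Total steps: 3. Longest linear sequence: 3 (1 → 3 → 5 → 8); kaempferol 6 enters at the last step.

The three steps most likely to fail, in order of risk:

Step 3, the proposed new step. Likely failure modes are competing arylation at the 7- or 4'-phenol, slow turnover from the stable chelate, oxidative loss of the flavonol, or erosion of ee. The fallback is protecting-group based and uses known chemistry; it sets out from kaempferol 6. Peracetylation (Ac2O, pyridine) gives kaempferol 3,5,7,4'-tetraacetate F4. Jurd exchange (BnBr, K2CO3, KI, acetone, reflux) replaces the two most labile acetates and gives 3,5-di-O-acetyl-4',7-di-O-benzylkaempferol F5. Methanolysis (K2CO3, MeOH) gives 4',7-di-O-benzylkaempferol F6, whose only reactive hydroxyl is the 3-OH. A conventional single-site Chan–Lam–Evans coupling with 5 (Cu(OAc)2, pyridine, 4 Å MS, CH2Cl2, air, rt) gives the 4',7-di-O-benzyl ether of the target F7. Hydrogenolysis (H2, Pd/C, EtOAc/THF) then comes back to the route at target 8.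

Step 2. Likely failure modes are transfer of both boron ends, protodeboronation of the remaining boronic acid, or difficult purification of the free boronic acid. The fallback masks one boron and sets out from 4 and 3. Condensation of 4 with one equivalent of 1,8-diaminonaphthalene (toluene, reflux) gives [4-(1H-naphtho[1,8-de][1,3,2]diazaborinin-2(3H)-yl)phenyl]boronic acid F2. The same rhodium-catalysed addition to 3 gives (2S)-5-hydroxy-7-methoxy-2-[4-(1H-naphtho[1,8-de][1,3,2]diazaborinin-2(3H)-yl)phenyl]chroman-4-one F3, in which the masked boron cannot transfer and which can be chromatographed. Acid hydrolysis (2 M H2SO4, THF, rt) leaves the stereocentre untouched and comes back to the route at 5.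

Step 1. Likely failure modes are O-methylation of a phenol by the amide acetal or incomplete ring closure. The fallback is a Claisen formylation and sets out from 1. Ethyl formate with NaH in THF gives the cyclic hemiacetal 2,5-dihydroxy-7-methoxychroman-4-one F1. Acid dehydration (HCl, AcOH) comes back to the route at 3.

**Further compounds**
F1 | step 1 | 2,5-dihydroxy-7-methoxychroman-4-one | COc1cc(O)c2c(c1)OC(O)CC2=O
F2 | step 2 | [4-(1H-naphtho[1,8-de][1,3,2]diazaborinin-2(3H)-yl)phenyl]boronic acid | OB(O)c1ccc(cc1)B1Nc2cccc3cccc(N1)c23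
F3 | step 2 | (2S)-5-hydroxy-7-methoxy-2-[4-(1H-naphtho[1,8-de][1,3,2]diazaborinin-2(3H)-yl)phenyl]chroman-4-one | COc1cc(O)c2c(c1)O[C@H](c1ccc(cc1)B1Nc3cccc4cccc(N1)c34)CC2=O
F4 | step 3 | kaempferol 3,5,7,4'-tetraacetate | CC(=O)Oc1ccc(cc1)-c1oc2cc(OC(C)=O)cc(OC(C)=O)c2c(=O)c1OC(C)=O
F5 | step 3 | 3,5-di-O-acetyl-4',7-di-O-benzylkaempferol | CC(=O)Oc1c(-c2ccc(OCc3ccccc3)cc2)oc2cc(OCc3ccccc3)cc(OC(C)=O)c2c1=O
F6 | step 3 | 4',7-di-O-benzylkaempferol | O=c1c(O)c(-c2ccc(OCc3ccccc3)cc2)oc2cc(OCc3ccccc3)cc(O)c12
F7 | step 3 | 7-(benzyloxy)-2-[4-(benzyloxy)phenyl]-5-hydroxy-3-{4-[(2S)-5-hydroxy-7-methoxy-4-oxo-3,4-dihydro-2H-chromen-2-yl]phenoxy}-4H-chromen-4-one | COc1cc(O)c2c(c1)O[C@H](c1ccc(Oc3c(-c4ccc(OCc5ccccc5)cc4)oc4cc(OCc5ccccc5)cc(O)c4c3=O)cc1)CC2=O
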